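## Retrosynthetic overview

1. Target 15 comes from cis-isoflavan-4-ol 13 in one acid/silane operation: ionic deoxygenation at C4 plus cleavage of three MOM ethers.
2. 13 comes from racemic isoflavanone 12 by asymmetric transfer hydrogenation with dynamic kinetic resolution, which sets C3.
3. 12 comes from Pd-catalysed α-arylation of chromanone 11 with aryl bromide 9 (C3–C1' bond).
4. 9 comes from o-vanillin: MOM protection, Baeyer–Villiger oxidation, O-prenylation, aromatic Claisen rearrangement (installs the 1,1-dimethylallyl group), para-bromination, MOM protection.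
5. No ring is built: the benzopyran (rings A and C) is bought as 7-hydroxychroman-4-one and ring B as o-vanillin.

Assumption: the single stereocentre in the SMILES is C3 of the chroman and reads as (S); MOMCl, prenyl bromide and NBS are treated as reagents and not numbered.

## Route

Step 1
Reactants: 1 2-hydroxy-3-methoxybenzaldehyde (o-vanillin)
Product: 2 3-methoxy-2-(methoxymethoxy)benzaldehyde
Conditions: NaH, MOMCl, DMF, 0 °C to rt
Reagents that add atoms: chloromethyl methyl ether (MOMCl), COCCl
Why: Williamson-type O-alkylation of the sodium phenoxide protects the future 3'-oxygen as a MOM acetal.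

Step 2
Reactants: 2 3-methoxy-2-(methoxymethoxy)benzaldehyde
Product: 4 3-methoxy-2-(methoxymethoxy)phenol, via aryl formate 3 (not isolated)
Conditions: mCPBA, CH2Cl2, 0 °C to rt; then K2CO3 (cat.), MeOH, rt
Reagents that add atoms: meta-chloroperoxybenzoic acid (mCPBA), OOC(=O)c1cccc(Cl)c1
Why: Baeyer–Villiger (Dakin-type) oxidation, in which the electron-rich ortho-alkoxy aryl group migrates to give the formate, whose methanolysis frees only the terminal phenol of the 3-methoxycatechol.

Step 3
Reactants: 4 3-methoxy-2-(methoxymethoxy)phenol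
Product: 5 1-methoxy-2-(methoxymethoxy)-3-[(3-methylbut-2-en-1-yl)oxy]benzene
Conditions: prenyl bromide, K2CO3, acetone, reflux
Reagents that add atoms: prenyl bromide (1-bromo-3-methylbut-2-ene), CC(C)=CCBr
Why: Williamson ether synthesis on the only free phenol gives the aryl prenyl ether needed for the Claisen rearrangement.

Step 4
Reactants: 5 1-methoxy-2-(methoxymethoxy)-3-[(3-methylbut-2-en-1-yl)oxy]benzene
Product: 7 3-methoxy-2-(methoxymethoxy)-6-(2-methylbut-3-en-2-yl)phenol, via ortho-dienone 6 (not isolated)
Conditions: PhNEt2, 190 °C, sealed tube, argon, 3 h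
Reagents that add atoms: none
Why: Aromatic Claisen rearrangement, a [3,3]-sigmatropic shift to the only free ortho carbon that bonds the Me2C terminus to the ring, followed by tautomerisation of the dienone to the 1,1-dimethylallyl phenol.

Step 5
Reactants: 7 3-methoxy-2-(methoxymethoxy)-6-(2-methylbut-3-en-2-yl)phenol
Product: 8 4-bromo-3-methoxy-2-(methoxymethoxy)-6-(2-methylbut-3-en-2-yl)phenol
Conditions: NBS (1.0 equiv), MeCN, −30 °C to 0 °C, dark
Reagents that add atoms: N-bromosuccinimide (NBS), O=C1CCC(=O)N1Br
Why: Electrophilic aromatic bromination goes to the one open position para to the free phenol (both ortho positions are blocked), and this ring substitution outruns attack on the hindered monosubstituted alkene.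

Step 6
Reactants: 8 4-bromo-3-methoxy-2-(methoxymethoxy)-6-(2-methylbut-3-en-2-yl)phenol
Product: 9 1-bromo-2-methoxy-3,4-bis(methoxymethoxy)-5-(2-methylbut-3-en-2-yl)benzene
Conditions: NaH, MOMCl, DMF, 0 °C to rt
Reagents that add atoms: chloromethyl methyl ether (MOMCl), COCCl
Why: Williamson-type O-alkylation masks the phenol so that the aryl bromide can enter the base-mediated cross-coupling.

Step 7
Reactants: 10 7-hydroxychroman-4-one
Product: 11 7-(methoxymethoxy)chroman-4-one
Conditions: MOMCl, K2CO3, acetone, rt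
Reagents that add atoms: chloromethyl methyl ether (MOMCl), COCCl
Why: Williamson-type O-alkylation of the acidic para-acyl phenol removes the competing phenoxide before enolate chemistry.

Step 8
Reactants: 9 1-bromo-2-methoxy-3,4-bis(methoxymethoxy)-5-(2-methylbut-3-en-2-yl)benzene; 11 7-(methoxymethoxy)chroman-4-one (1.3 equiv)
Product: 12 rac-7-(methoxymethoxy)-3-[2-methoxy-3,4-bis(methoxymethoxy)-5-(2-methylbut-3-en-2-yl)phenyl]chroman-4-one
Conditions: Pd2(dba)3, P(t-Bu)3, NaOtBu, toluene, 70 °C
Reagents that add atoms: none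
Why: Buchwald–Hartwig–Miura ketone α-arylation, in which the sodium enolate of 11 couples with the arylpalladium bromide formed from 9 and zerovalent palladium to make the C3–C1' bond, the new stereocentre being racemic on purpose.

Step 9
Reactants: 12 rac-7-(methoxymethoxy)-3-[2-methoxy-3,4-bis(methoxymethoxy)-5-(2-methylbut-3-en-2-yl)phenyl]chroman-4-one
Product: 13 (3S,4S)-7-(methoxymethoxy)-3-[2-methoxy-3,4-bis(methoxymethoxy)-5-(2-methylbut-3-en-2-yl)phenyl]chroman-4-ol (cis)
Conditions: RuCl(p-cymene)[(S,S)-TsDPEN] (3 mol %), HCO2H/Et3N 5:2, EtOAc, 40 °C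
Reagents that add atoms: none
Why: Noyori–Ikariya asymmetric transfer hydrogenation with dynamic kinetic resolution, in which C3 epimerises through the enol while the (S,S) catalyst reduces the aryl ketone to the (4S)-alcohol and takes only the ketone enantiomer that gives the cis product, so C3 becomes (S).

Step 10
Reactants: 13 (3S,4S)-7-(methoxymethoxy)-3-[2-methoxy-3,4-bis(methoxymethoxy)-5-(2-methylbut-3-en-2-yl)phenyl]chroman-4-ol
Product: 15 (3S)-3-[3,4-dihydroxy-2-methoxy-5-(2-methylbut-3-en-2-yl)phenyl]-3,4-dihydro-2H-chromen-7-ol, via tris-MOM isoflavan 14 (not isolated)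
Conditions: Et3SiH (10 equiv), TFA/CH2Cl2 1:4, −20 °C, then rt
Reagents that add atoms: none
Why: Kursanov–Parnes ionic hydrogenation, in which TFA ionises the C4 alcohol to a cation stabilised by O1 and the para C7 oxygen and Et3SiH traps it before the C3 proton is lost so C3 stays (S), after which the same acid cleaves the three MOM acetals on warming while the silane scavenges the methoxymethyl cations.

## Compound list

1 | 2-hydroxy-3-methoxybenzaldehyde (o-vanillin) | COc1cccc(C=O)c1O | starting material
2 | 3-methoxy-2-(methoxymethoxy)benzaldehyde | COCOc1c(OC)cccc1C=O | intermediate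
3 | 3-methoxy-2-(methoxymethoxy)phenyl formate | COCOc1c(OC)cccc1OC=O | intermediate
4 | 3-methoxy-2-(methoxymethoxy)phenol | COCOc1c(OC)cccc1O | intermediate
5 | 1-methoxy-2-(methoxymethoxy)-3-[(3-methylbut-2-en-1-yl)oxy]benzene | COCOc1c(OC)cccc1OCC=C(C)C | intermediate
6 | 3-methoxy-2-(methoxymethoxy)-6-(2-methylbut-3-en-2-yl)cyclohexa-2,4-dien-1-one | C=CC(C)(C)C1C=CC(OC)=C(OCOC)C1=O | intermediate
7 | 3-methoxy-2-(methoxymethoxy)-6-(2-methylbut-3-en-2-yl)phenol | C=CC(C)(C)c1ccc(OC)c(OCOC)c1O | intermediate
8 | 4-bromo-3-methoxy-2-(methoxymethoxy)-6-(2-methylbut-3-en-2-yl)phenol | C=CC(C)(C)c1cc(Br)c(OC)c(OCOC)c1O | intermediate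
9 | 1-bromo-2-methoxy-3,4-bis(methoxymethoxy)-5-(2-methylbut-3-en-2-yl)benzene | C=CC(C)(C)c1cc(Br)c(OC)c(OCOC)c1OCOC | intermediate
10 | 7-hydroxychroman-4-one | O=C1CCOc2cc(O)ccc12 | starting material
11 | 7-(methoxymethoxy)chroman-4-one | COCOc1ccc2c(c1)OCCC2=O | intermediate
12 | rac-7-(methoxymethoxy)-3-[2-methoxy-3,4-bis(methoxymethoxy)-5-(2-methylbut-3-en-2-yl)phenyl]chroman-4-one (racemic) | C=CC(C)(C)c1cc(C2COc3cc(OCOC)ccc3C2=O)c(OC)c(OCOC)c1OCOC | intermediate
13 | (3S,4S)-7-(methoxymethoxy)-3-[2-methoxy-3,4-bis(methoxymethoxy)-5-(2-methylbut-3-en-2-yl)phenyl]chroman-4-ol | C=CC(C)(C)c1cc([C@H]2COc3cc(OCOC)ccc3[C@H]2O)c(OC)c(OCOC)c1OCOC | intermediate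
14 | (3S)-7-(methoxymethoxy)-3-[2-methoxy-3,4-bis(methoxymethoxy)-5-(2-methylbut-3-en-2-yl)phenyl]chroman | C=CC(C)(C)c1cc([C@H]2COc3cc(OCOC)ccc3C2)c(OC)c(OCOC)c1OCOC | intermediate
15 | (3S)-3-[3,4-dihydroxy-2-methoxy-5-(2-methylbut-3-en-2-yl)phenyl]-3,4-dihydro-2H-chromen-7-ol | C=CC(C)(C)c1cc([C@H]2COc3cc(O)ccc3C2)c(OC)c(O)c1O | target

## Step count and risks

Total steps: 10. Longest linear sequence: 9 (steps 1–6, then 8–10); step 7 is a one-step side branch.

Steps most likely to fail:

**Step 4 (Claisen rearrangement).** The prenyl ether can give the para-prenyl isomer by a further Cope shift, and the product can undergo abnormal Claisen rearrangement or cyclise to a dihydrobenzofuran on prolonged heating. Fallback: the tertiary allyl group is installed by cross-coupling instead of rearrangement, setting out from 4 and returning at 9. Compound 4 is protected (NaH, MOMCl, DMF) to 1-methoxy-2,3-bis(methoxymethoxy)benzene F1. Directed ortho-lithiation next to the terminal MOM ether (n-BuLi, TMEDA, THF, 0 °C) and an I2 quench give 1-iodo-4-methoxy-2,3-bis(methoxymethoxy)benzene F2. A branched-selective (γ) Suzuki–Miyaura coupling with 3-methylbut-2-enylboronic acid pinacol ester (Pd(OAc)2, bulky biarylphosphine, K3PO4, aqueous THF) gives 1-methoxy-2,3-bis(methoxymethoxy)-4-(2-methylbut-3-en-2-yl)benzene F3. NBS in MeCN then brominates ortho to the methoxy group (para to a MOM ether) and delivers 9.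

**Step 8 (α-arylation).** The strongly basic enolate of 11 can ring-open by retro-oxa-Michael reaction or self-condense, and the aryl bromide is electron-rich and ortho-substituted. Fallback: a base-free coupling of a preformed enolate, setting out from 11 and returning at 12. Compound 11 is converted (TMSOTf, Et3N, CH2Cl2, 0 °C) into trimethyl{[7-(methoxymethoxy)-2H-chromen-4-yl]oxy}silane F4. This is coupled with 9 under fluoride activation (Pd2(dba)3, P(t-Bu)3, Bu3SnF, CsF, toluene, 85 °C) to give 12.

**Step 10 (ionic deoxygenation and global deprotection).** The C4 cation may lose the C3 proton to give the isoflav-3-ene, which would erode the ee, and the free phenol next to the 1,1-dimethylallyl group may cyclise in acid. Fallback: radical instead of cationic deoxygenation, setting out from 13 and returning at 14. Compound 13 is converted (NaH, CS2, then MeI, THF) into O-{(3S,4S)-7-(methoxymethoxy)-3-[2-methoxy-3,4-bis(methoxymethoxy)-5-(2-methylbut-3-en-2-yl)phenyl]chroman-4-yl} S-methyl carbonodithioate F5. Barton–McCombie reduction (Bu3SnH, AIBN, toluene, 80 °C) gives 14 without a cation next to C3. Only the MOM cleavage of step 10 then remains, which still needs acid, so this answers the racemisation risk and not the cyclisation risk.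

## Further compounds

F1 | step 4 | 1-methoxy-2,3-bis(methoxymethoxy)benzene | COCOc1cccc(OC)c1OCOC
F2 | step 4 | 1-iodo-4-methoxy-2,3-bis(methoxymethoxy)benzene | COCOc1c(I)ccc(OC)c1OCOC
F3 | step 4 | 1-methoxy-2,3-bis(methoxymethoxy)-4-(2-methylbut-3-en-2-yl)benzene | C=CC(C)(C)c1ccc(OC)c(OCOC)c1OCOC
F4 | step 8 | trimethyl{[7-(methoxymethoxy)-2H-chromen-4-yl]oxy}silane | COCOc1ccc2c(c1)OCC=C2O[Si](C)(C)C
F5 | step 10 | O-{(3S,4S)-7-(methoxymethoxy)-3-[2-methoxy-3,4-bis(methoxymethoxy)-5-(2-methylbut-3-en-2-yl)phenyl]chroman-4-yl} S-methyl carbonodithioate | C=CC(C)(C)c1cc([C@H]2COc3cc(OCOC)ccc3[C@H]2OC(=S)SC)c(OC)c(OCOC)c1OCOC
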